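**Retrosynthetic overview**
1. Ring B has one free OH (C3') para to its only C–H (C6'). The two carbons between them (C4', C5') both carry OMe, so O–C3'–C4'(OMe)–C5'(OMe)–C6' is read as 3,4-dimethoxyfuran with its ring oxygen still bridging C3' and C6'.
2. Key disconnection: C2'–C3' and C1'–C6', by [4+2] addition of that furan to a bromoethynyl group on chromone C2. The alkyne carbons become C1' and C2', and Br holds the place of the 2'-OMe.
3. Ring order: ring A is bought, pyrone ring C comes from an oxalate Claisen condensation and cyclodehydration, the furan from a double Claisen condensation, and ring B closes last as a 7-oxanorbornadiene.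
4. End game: Br to OMe by addition–elimination, acid-induced C6'–O cleavage with aromatisation to the 3'-phenol, then hydrogenolysis of the 5-O-benzyl group.
5. The bromoalkyne is made from the chromone-2-carbaldehyde by dibromoolefination and dehydrobromination, so no methanolic base meets the electrophilic aldehyde.

Key step: step 11

Assumption: 16 and 17 (and F2, F3) are racemates with one enantiomer drawn. The target is achiral, so the bridgehead centres are transient and need no absolute control.

**Step 1**
Reactants: 1 dimethyl diglycolate; 2 dimethyl oxalate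
Product: 3 dimethyl 3,4-dihydroxyfuran-2,5-dicarboxylate
Conditions: NaOMe (2.2 equiv), MeOH, reflux; then aq. HCl
Reagents that add atoms: none
Why: Hinsberg-type double Claisen condensation: each CH2 next to the ether oxygen of 1 is acylated by one carbonyl of the non-enolisable oxalate 2, and the cyclic 3,4-dione enolises to the aromatic dihydroxyfuran, whose disodium salt pulls the equilibria forward.

**Step 2**
Reactants: 3 dimethyl 3,4-dihydroxyfuran-2,5-dicarboxylate
Product: 4 dimethyl 3,4-dimethoxyfuran-2,5-dicarboxylate
Conditions: Me2SO4, K2CO3, acetone, reflux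
Reagents that add atoms: dimethyl sulfate, COS(=O)(=O)OC
Why: Williamson-type O-methylation of the two acidic enolic hydroxyls, for which the hard electrophile with K2CO3 in acetone favours oxygen over carbon and leaves the esters untouched.

**Step 3**
Reactants: 4 dimethyl 3,4-dimethoxyfuran-2,5-dicarboxylate
Product: 5 3,4-dimethoxyfuran-2,5-dicarboxylic acid
Conditions: NaOH, H2O–MeOH, reflux; then aq. HCl
Reagents that add atoms: sodium hydroxide, [Na+].[OH-]
Why: Plain ester saponification (acyl–oxygen cleavage by hydroxide), to which the methyl enol ethers and the carboxylate-deactivated furan ring are inert.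

**Step 4**
Reactants: 5 3,4-dimethoxyfuran-2,5-dicarboxylic acid
Product: 6 3,4-dimethoxyfuran
Conditions: Cu powder (cat.), quinoline, 200–220 °C, product distilled out
Reagents that add atoms: none
Why: Copper-mediated thermal protodecarboxylation of a furan-2,5-dicarboxylic acid, the classical access to free furan alpha-positions, with the volatile product removed from the hot zone by distillation.

**Step 5**
Reactants: 7 2',6'-dihydroxy-4'-methoxyacetophenone
Product: 8 2'-benzyloxy-6'-hydroxy-4'-methoxyacetophenone
Conditions: BnBr (1.0 equiv), K2CO3, acetone, reflux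
Reagents that add atoms: benzyl bromide, BrCc1ccccc1
Why: Williamson etherification in which the two hydroxyls of 7 are equivalent, so only one mono-ether exists, and the remaining hydroxyl is held in a strong hydrogen bond to the ketone, which slows a second alkylation.

**Step 6**
Reactants: 8 2'-benzyloxy-6'-hydroxy-4'-methoxyacetophenone; 9 diethyl oxalate
Product: 11 ethyl 5-benzyloxy-7-methoxy-4-oxo-4H-chromene-2-carboxylate, via diketo ester 10 (not isolated)
Conditions: NaOEt (3.5 equiv), EtOH, reflux; then ethanolic HCl, 60 °C
Reagents that add atoms: none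
Why: Crossed Claisen condensation of the methyl ketone enolate with non-enolisable diethyl oxalate, then acid-catalysed cyclodehydration (free phenol onto the C2 ketone, loss of water), the standard chromone-2-carboxylate synthesis, kept mild in acid so that the peri benzyl ether stays on.

**Step 7**
Reactants: 11 ethyl 5-benzyloxy-7-methoxy-4-oxo-4H-chromene-2-carboxylate
Product: 12 5-benzyloxy-2-(hydroxymethyl)-7-methoxy-4H-chromen-4-one
Conditions: NaBH4, MeOH–THF, 0 °C
Reagents that add atoms: none
Why: Chemoselective borohydride reduction: the C2 ester is activated by the electron-poor pyrone and the adjacent ring oxygen, whereas C4=O is a vinylogous ester further deactivated by the 5- and 7-alkoxy donors, as exploited for other chromone-2-carboxylates.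

**Step 8**
Reactants: 12 5-benzyloxy-2-(hydroxymethyl)-7-methoxy-4H-chromen-4-one
Product: 13 5-benzyloxy-7-methoxy-4-oxo-4H-chromene-2-carbaldehyde
Conditions: Dess–Martin periodinane, CH2Cl2, 0 °C to rt, non-aqueous work-up
Reagents that add atoms: none
Why: Dess–Martin oxidation of a primary alcohol under neutral, anhydrous conditions stops at the aldehyde and spares the benzyl ether and the chromone.

**Step 9**
Reactants: 13 5-benzyloxy-7-methoxy-4-oxo-4H-chromene-2-carbaldehyde
Product: 14 5-benzyloxy-2-(2,2-dibromovinyl)-7-methoxy-4H-chromen-4-one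
Conditions: CBr4, PPh3, CH2Cl2, 0 °C
Reagents that add atoms: carbon tetrabromide, BrC(Br)(Br)Br
Why: Ramirez dibromoolefination (first stage of the Corey–Fuchs sequence), a Wittig reaction of Ph3P=CBr2 that is fast with electron-poor aldehydes and does not touch the unreactive C4 carbonyl.

**Step 10**
Reactants: 14 5-benzyloxy-2-(2,2-dibromovinyl)-7-methoxy-4H-chromen-4-one
Product: 15 5-benzyloxy-2-(bromoethynyl)-7-methoxy-4H-chromen-4-one
Conditions: DBU (1.5 equiv), MeCN, 0 °C to rt
Reagents that add atoms: none
Why: Base-induced anti dehydrobromination of a 1,1-dibromoalkene to the 1-bromoalkyne, a known E2 process with DBU that is eased by the electron-poor chromonyl group and needs neither organolithium nor alkoxide.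

**Step 11**
Reactants: 15 5-benzyloxy-2-(bromoethynyl)-7-methoxy-4H-chromen-4-one; 6 3,4-dimethoxyfuran
Product: 16 racemic 5-benzyloxy-2-[(1R,4R)-3-bromo-5,6-dimethoxy-7-oxabicyclo[2.2.1]hepta-2,5-dien-2-yl]-7-methoxy-4H-chromen-4-one (bicycle C1 = C6', C2 = C1', C3 = C2', C4 = C3'; bridgeheads tied cis by the oxygen bridge)
Conditions: 6 (4 equiv), toluene (about 2 M), solid NaHCO3, BHT, Ar, dark, sealed tube, 85 °C
Reagents that add atoms: none
Why: Concerted, suprafacial normal-electron-demand [4+2] cycloaddition: the high-lying HOMO of the doubly oxygenated furan 6 meets the LUMO of the alkyne in 15, which is lowered by bromine and by conjugation through C2=C3 to the C4 carbonyl, and C2'–C3' and C1'–C6' form together. The closest known reaction type is the Diels–Alder addition of furans to 3-bromopropiolates and bromoethynyl ketones; here the acceptor acts one vinylogous link further away, which is offset by the far more reactive diene, its excess, high concentration and moderate heat. The six-membered carbocycle of ring B closes by intermolecular cycloaddition across furan C2 and C5, the furan oxygen remaining as a one-atom bridge between C3' and C6' (7-oxanorbornadiene). Both new stereocentres are the bridgeheads, whose relative configuration is dictated by the bridge geometry, so only a single racemic diastereomer is possible and both centres vanish on aromatisation. Regioselectivity is not required because 6 is symmetric; the selectivity that is required is alkyne over the chromone C2=C3 bond, secured because that alkene is trisubstituted, carries the O1 donor and is part of the pyrone, while the linear alkyne is sterically open. A second addition of 6 is disfavoured since the acceptor alkene C1'=C2' of 16 is tetrasubstituted, and solid NaHCO3 keeps traces of HBr from opening the bridge early.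

**Step 12**
Reactants: 16 bromo-oxanorbornadienyl chromone
Product: 17 racemic 5-benzyloxy-7-methoxy-2-[(1R,4S)-3,5,6-trimethoxy-7-oxabicyclo[2.2.1]hepta-2,5-dien-2-yl]-4H-chromen-4-one (same spatial arrangement as 16; the C4 descriptor changes only through ligand priorities)
Conditions: NaOMe (1.2 equiv), MeOH–THF, 0 °C
Reagents that add atoms: sodium methoxide, C[O-].[Na+]
Why: Nucleophilic vinylic substitution by addition–elimination, as known for 2-bromo-7-oxa- and 7-azanorbornadienes with an acceptor on the neighbouring carbon: methoxide adds to C2', the delta carbon of the O=C4–C3=C2–C1'=C2' dienone, with relief of strain, and the extended enolate expels bromide; should the enolate expel the C6' bridge oxygen instead, loss of HBr would lead to the same arene 18.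

**Step 13**
Reactants: 17 trimethoxy-oxanorbornadienyl chromone
Product: 18 5-benzyloxy-3'-hydroxy-7,2',4',5'-tetramethoxyflavone
Conditions: TFA (cat.), anhydrous CH2Cl2, 0 °C to rt
Reagents that add atoms: none
Why: Acid-catalysed isomerisation of a 7-oxanorbornadiene to a phenol: protonation of the bridge oxygen and heterolysis of C6'–O gives a pentadienyl cation with its charge on C2', C4' and C6', two of which bear OMe donors, whereas C3'–O cleavage would place charge on the chromonyl-bearing C1', so the oxygen should stay on C3' and loss of the C3' proton aromatises ring B.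

**Step 14**
Reactants: 18 5-benzyloxy-3'-hydroxy-7,2',4',5'-tetramethoxyflavone
Product: 19 5,3'-dihydroxy-7,2',4',5'-tetramethoxyflavone
Conditions: H2 (1 atm), Pd/C, EtOAc–MeOH, rt
Reagents that add atoms: none
Why: Catalytic hydrogenolysis of a benzyl aryl ether, routine for 5-O-benzyl flavones, is faster at one atmosphere than saturation of the cross-conjugated C2=C3 bond, and the methyl ethers are inert.

**Compound list**
1 | dimethyl diglycolate | COC(=O)COCC(=O)OC | starting material
2 | dimethyl oxalate | COC(=O)C(=O)OC | starting material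
3 | dimethyl 3,4-dihydroxyfuran-2,5-dicarboxylate | COC(=O)c1oc(C(=O)OC)c(O)c1O | intermediate
4 | dimethyl 3,4-dimethoxyfuran-2,5-dicarboxylate | COC(=O)c1oc(C(=O)OC)c(OC)c1OC | intermediate
5 | 3,4-dimethoxyfuran-2,5-dicarboxylic acid | OC(=O)c1oc(C(=O)O)c(OC)c1OC | intermediate
6 | 3,4-dimethoxyfuran | COc1cocc1OC | intermediate
7 | 2',6'-dihydroxy-4'-methoxyacetophenone | CC(=O)c1c(O)cc(OC)cc1O | starting material
8 | 2'-benzyloxy-6'-hydroxy-4'-methoxyacetophenone | CC(=O)c1c(O)cc(OC)cc1OCc1ccccc1 | intermediate
9 | diethyl oxalate | CCOC(=O)C(=O)OCC | starting material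
10 | ethyl 4-(2-benzyloxy-6-hydroxy-4-methoxyphenyl)-2,4-dioxobutanoate (not isolated) | CCOC(=O)C(=O)CC(=O)c1c(O)cc(OC)cc1OCc1ccccc1 | intermediate
11 | ethyl 5-benzyloxy-7-methoxy-4-oxo-4H-chromene-2-carboxylate | CCOC(=O)c1cc(=O)c2c(OCc3ccccc3)cc(OC)cc2o1 | intermediate
12 | 5-benzyloxy-2-(hydroxymethyl)-7-methoxy-4H-chromen-4-one | OCc1cc(=O)c2c(OCc3ccccc3)cc(OC)cc2o1 | intermediate
13 | 5-benzyloxy-7-methoxy-4-oxo-4H-chromene-2-carbaldehyde | O=Cc1cc(=O)c2c(OCc3ccccc3)cc(OC)cc2o1 | intermediate
14 | 5-benzyloxy-2-(2,2-dibromovinyl)-7-methoxy-4H-chromen-4-one | BrC(Br)=Cc1cc(=O)c2c(OCc3ccccc3)cc(OC)cc2o1 | intermediate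
15 | 5-benzyloxy-2-(bromoethynyl)-7-methoxy-4H-chromen-4-one | BrC#Cc1cc(=O)c2c(OCc3ccccc3)cc(OC)cc2o1 | intermediate
16 | racemic 5-benzyloxy-2-[(1R,4R)-3-bromo-5,6-dimethoxy-7-oxabicyclo[2.2.1]hepta-2,5-dien-2-yl]-7-methoxy-4H-chromen-4-one | COC1=C(OC)[C@@H]2O[C@H]1C(Br)=C2c3cc(=O)c4c(OCc5ccccc5)cc(OC)cc4o3 | intermediate
17 | racemic 5-benzyloxy-7-methoxy-2-[(1R,4S)-3,5,6-trimethoxy-7-oxabicyclo[2.2.1]hepta-2,5-dien-2-yl]-4H-chromen-4-one | COC1=C(OC)[C@@H]2O[C@H]1C(OC)=C2c3cc(=O)c4c(OCc5ccccc5)cc(OC)cc4o3 | intermediate
18 | 5-benzyloxy-3'-hydroxy-7,2',4',5'-tetramethoxyflavone | COc1cc(OCc2ccccc2)c2c(=O)cc(-c3cc(OC)c(OC)c(O)c3OC)oc2c1 | intermediate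
19 | 5,3'-dihydroxy-7,2',4',5'-tetramethoxyflavone | COc1cc(O)c2c(=O)cc(-c3cc(OC)c(OC)c(O)c3OC)oc2c1 | target

**Step count**
Total steps: 14 (4 for the furan, 6 for the bromoalkyne, 4 from their union).
Longest linear sequence: 10 steps (steps 5 to 14, from 7).

**Steps most likely to fail**

1. **Step 11.**
   - Risk: the cycloaddition may be too slow because the carbonyl activates the alkyne only through the C2=C3 bond. Thermal decay of the bromoalkyne, cycloreversion at the temperature needed, or early acid-triggered opening of the bridge could then take over.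
   - Fallback: it sets out from 6 (with 8 as ring A partner) and returns at 19. The cycloaddition is moved to a dienophile of the established class, and the pyrone ring is built afterwards.
   - Methyl propiolate is brominated (NBS, cat. AgNO3, acetone) to methyl 3-bromopropiolate F1.
   - F1 should add to 6 near room temperature to give racemic methyl (1R,4R)-3-bromo-5,6-dimethoxy-7-oxabicyclo[2.2.1]hepta-2,5-diene-2-carboxylate F2.
   - NaOMe in MeOH exchanges bromide to give racemic methyl (1R,4S)-3,5,6-trimethoxy-7-oxabicyclo[2.2.1]hepta-2,5-diene-2-carboxylate F3.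
   - Catalytic TFA aromatises F3 to methyl 3-hydroxy-2,4,5-trimethoxybenzoate F4, and BnBr with K2CO3 gives methyl 3-benzyloxy-2,4,5-trimethoxybenzoate F5.
   - Claisen condensation of F5 with the dianion of 8 (LiHMDS, THF) gives 1-(2-benzyloxy-6-hydroxy-4-methoxyphenyl)-3-(3-benzyloxy-2,4,5-trimethoxyphenyl)propane-1,3-dione F6.
   - Cyclodehydration (TsOH, toluene, 80 °C) gives 5,3'-dibenzyloxy-7,2',4',5'-tetramethoxyflavone F7, and hydrogenolysis of both benzyl ethers (H2, Pd/C) leads to 19.

2. **Step 12.**
   - Risk: methoxide may attack chromone C2 and open the pyrone ring, or a second molecule of methanol may add to the strained enol ether, in competition with clean exchange of bromide.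
   - Fallback: it sets out from 16 and returns at 18, reversing the order so that aromatisation comes first and substitution happens on the arene.
   - Catalytic TFA in CH2Cl2 should open the bridge of 16 at C6'–O, because the alternative cation would place charge on the chromonyl-bearing C1'. This gives 5-benzyloxy-2'-bromo-3'-hydroxy-7,4',5'-trimethoxyflavone F8.
   - An Ullmann-type methoxylation (CuI, NaOMe, MeOH–DMF, 110 °C), the reaction used to turn ortho-bromophenols into ortho-methoxyphenols, replaces the aryl bromide and gives 18.

3. **Step 10.**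
   - Risk: the amidine base may attack the freshly formed electrophilic bromoalkyne or chromone C2, or the elimination may stall.
   - Fallback: it sets out from 13 and returns at 15, installing the halogen last under non-basic conditions.
   - Ohira–Bestmann homologation (dimethyl (1-diazo-2-oxopropyl)phosphonate, K2CO3, MeOH, 0 °C) gives 5-benzyloxy-2-ethynyl-7-methoxy-4H-chromen-4-one F9.
   - Electrophilic bromination of the terminal alkyne (NBS, cat. AgNO3, acetone, rt) gives 15.

**Further compounds**
F1 | step 11 | methyl 3-bromopropiolate | COC(=O)C#CBr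
F2 | step 11 | racemic methyl (1R,4R)-3-bromo-5,6-dimethoxy-7-oxabicyclo[2.2.1]hepta-2,5-diene-2-carboxylate | COC1=C(OC)[C@@H]2O[C@H]1C(Br)=C2C(=O)OC
F3 | step 11 | racemic methyl (1R,4S)-3,5,6-trimethoxy-7-oxabicyclo[2.2.1]hepta-2,5-diene-2-carboxylate | COC1=C(OC)[C@@H]2O[C@H]1C(OC)=C2C(=O)OC
F4 | step 11 | methyl 3-hydroxy-2,4,5-trimethoxybenzoate | COC(=O)c1cc(OC)c(OC)c(O)c1OC
F5 | step 11 | methyl 3-benzyloxy-2,4,5-trimethoxybenzoate | COC(=O)c1cc(OC)c(OC)c(OCc2ccccc2)c1OC
F6 | step 11 | 1-(2-benzyloxy-6-hydroxy-4-methoxyphenyl)-3-(3-benzyloxy-2,4,5-trimethoxyphenyl)propane-1,3-dione | COc1cc(O)c(C(=O)CC(=O)c2cc(OC)c(OC)c(OCc3ccccc3)c2OC)c(OCc2ccccc2)c1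
F7 | step 11 | 5,3'-dibenzyloxy-7,2',4',5'-tetramethoxyflavone | COc1cc(OCc2ccccc2)c2c(=O)cc(-c3cc(OC)c(OC)c(OCc4ccccc4)c3OC)oc2c1
F8 | step 12 | 5-benzyloxy-2'-bromo-3'-hydroxy-7,4',5'-trimethoxyflavone | COc1cc(OCc2ccccc2)c2c(=O)cc(-c3cc(OC)c(OC)c(O)c3Br)oc2c1
F9 | step 10 | 5-benzyloxy-2-ethynyl-7-methoxy-4H-chromen-4-one | C#Cc1cc(=O)c2c(OCc3ccccc3)cc(OC)cc2o1
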